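**Retrosynthetic overview**
- The butenolide ring is made last, by ring-closing metathesis of an allyl 2-alkylacrylate. This ester comes from the enol triflate of a side-chain methyl ketone by alkoxycarbonylation.
- The quaternary C4 is set by conjugate reduction and methylation of the C3=C4 enoate that the key step leaves behind, with both carbonyl groups masked meanwhile.
- Rings A and B are made together by an intramolecular Diels–Alder reaction of an acyclic triene, which closes C1–C2 and C5–C10 in one operation.
- Enabling feature: in ring A the formyl-bearing C10 and the ester-bearing C4 flank C5. C1=C10 is therefore the C=C of a 2-substituted acrolein and C2=C3–C4=C5 is a polarity-matched 2-carbomethoxy-diene. C5–C10 is the bond shared by rings A and B, so C6–C9 is a four-carbon tether with the stereocentre C9 next to the dienophile.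
- The triene comes from (R)-limonene, which supplies C7–C13, C17, C20 and the configuration of C9. Order of ring formation: A and B at once, then the lactone.

Key step: step 7

Remark: labdane numbering is used for all compounds, acyclic ones included (C1–C10 decalin, C11–C16 side chain, C17 exocyclic CH2, C18/C19 on C4, C20 on C10). The target is read as the normal labdane series: 5α-H, 9α-H, 10β-CHO, 4α-CH3, 4β-CO2Me.

**Step 1**
Reactants: 1 (R)-(+)-limonene; 2 3-bromo-1-(trimethylsilyl)prop-1-yne
Product: 4 trimethyl{5-[(1R)-4-methylcyclohex-3-en-1-yl]hex-5-en-1-yn-1-yl}silane, via 10-lithiolimonene 3 (not isolated)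
Conditions: n-BuLi, Me2NCH2CH2NMe2 (TMEDA), hexane, rt, 16 h; then 2, THF, −78 °C → rt
Reagents that add atoms: none
Why: Allylic lithiation removes a proton of the isopropenyl methyl group to give the symmetrical 2-substituted allyllithium 3, so its SN2 alkylation by the propargylic bromide has no regiochemical choice and the ring stereocentre (the future C9) is not touched.

**Step 2**
Reactants: 4 trimethyl{5-[(1R)-4-methylcyclohex-3-en-1-yl]hex-5-en-1-yn-1-yl}silane
Product: 6 methyl 6-[(1R)-4-methylcyclohex-3-en-1-yl]hept-6-en-2-ynoate, via lithium acetylide 5 (not isolated)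
Conditions: MeLi·LiBr, THF, 0 °C → rt; then ClCO2Me, −78 → 0 °C
Reagents that add atoms: methyl chloroformate, COC(=O)Cl
Why: Silicon–lithium exchange of the alkynylsilane with MeLi gives acetylide 5, which is C-acylated by the chloroformate (acetylide carboxylation) to install C19.

**Step 3**
Reactants: 6 methyl 6-[(1R)-4-methylcyclohex-3-en-1-yl]hept-6-en-2-ynoate
Product: 7 methyl (2E)-6-[(1R)-4-methylcyclohex-3-en-1-yl]-2-(tributylstannyl)hepta-2,6-dienoate
Conditions: Bu3SnH, Pd(PPh3)4 (2 mol %), THF, 0 °C → rt
Reagents that add atoms: tributyltin hydride, CCCC[SnH](CCCC)CCCC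
Why: Hydrostannation of a 2-alkynoate under zerovalent palladium catalysis is a syn addition that places tin on the carbon next to the ester, so the chain (C6) ends up cis to CO2Me while the isolated alkenes stay untouched.

**Step 4**
Reactants: 7 methyl (2E)-6-[(1R)-4-methylcyclohex-3-en-1-yl]-2-(tributylstannyl)hepta-2,6-dienoate
Product: 8 methyl (2Z)-2-ethenyl-6-[(1R)-4-methylcyclohex-3-en-1-yl]hepta-2,6-dienoate
Conditions: CH2=CHBr (1 M in THF), Pd2(dba)3 (2.5 mol %), AsPh3 (20 mol %), CuI (20 mol %), NMP, 40 °C, sealed tube
Reagents that add atoms: vinyl bromide, C=CBr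
Why: The Stille coupling (CuI co-catalysis for the hindered α-stannyl acrylate) goes with retention at the alkenyl carbon, so C6 stands trans to the new vinyl group, the outside position that the cycloaddition needs.

**Step 5**
Reactants: 8 methyl (2Z)-2-ethenyl-6-[(1R)-4-methylcyclohex-3-en-1-yl]hepta-2,6-dienoate
Product: 11 methyl (2Z,7R)-2-ethenyl-6-methylidene-10-oxo-7-(2-oxoethyl)undec-2-enoate, via ring epoxide 9 (not isolated), via ring 1,2-diol 10 (not isolated)
Conditions: mCPBA (1.0 equiv), CH2Cl2, −10 °C; concentrate; H5IO6, THF/H2O, 0 °C → rt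
Reagents that add atoms: mCPBA, OOC(=O)c1cccc(Cl)c1; water, O
Why: Prilezhaev epoxidation with one equivalent of peracid picks the trisubstituted ring alkene as the most electron-rich of the four C=C bonds, and periodic acid opens the crude epoxide to the glycol and cleaves it (Malaprade cleavage), freeing C20 as aldehyde and C13 as methyl ketone without touching C9.

**Step 6**
Reactants: 11 methyl (2Z,7R)-2-ethenyl-6-methylidene-10-oxo-7-(2-oxoethyl)undec-2-enoate
Product: 12 methyl (2Z,7S)-2-ethenyl-7-(1-formylethenyl)-6-methylidene-10-oxoundec-2-enoate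
Conditions: 37% aq CH2O, pyrrolidine (10 mol %), propionic acid (10 mol %), i-PrOH, rt; used at once
Reagents that add atoms: formaldehyde, C=O
Why: Amine-catalysed Mannich condensation with formaldehyde and loss of the amine (α-methylenation of an aldehyde) acts only on the CH2 next to the aldehyde, formaldehyde should outrun the internal ketone as electrophile for the enamine, and C9 is not acidified (its descriptor changes only because the priorities change).

**Step 7**
Reactants: 12 methyl (2Z,7S)-2-ethenyl-7-(1-formylethenyl)-6-methylidene-10-oxoundec-2-enoate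
Product: 13 methyl 13,20-dioxo-14,15,18-trinorlabda-3,8(17)-dien-19-oate (trans-fused; 5α-H, 9α-H, 10β-CHO)
Conditions: Me2AlCl (2.2 equiv), CH2Cl2 (0.005 M), −78 → −30 °C; aq NaHCO3
Reagents that add atoms: none
Why: Me2AlCl binds the formyl oxygen (a second equivalent rests on the ketone) and the activated 2-substituted acrolein C1=C10 adds suprafacially across the s-cis diene C2=C3–C4=C5 in one concerted but asynchronous [4+2] cycloaddition, in which C1 (the acceptor β-carbon) bonds to the ester-free diene terminus C2 slightly ahead of C10 bonding to C5 (the β-carbon of the dienoate), so both partners are polarity-matched. The closest known reaction type is the Lewis-acid-promoted type 1 intramolecular Diels–Alder reaction of 1,7,9-decatrienes that carry an enal dienophile. Ring A closes as the cyclohexene of the cycloaddition (it holds both new bonds), and ring B closes through C5–C10 alone in the fused mode, the only one a four-carbon tether (C6–C9) allows, with the tether folded chair-like. For C5 and C10, the geometry of C4=C5 (C6 outside) together with the formyl-endo, tether-exo transition state puts CHO trans to H-5, which is the trans-decalin; this preference rests on secondary orbital overlap strengthened by the Lewis acid and on the C4 ester, which sits on the inner diene carbon next to the tether and is pressed against the C6/C7 methylenes in the tether-endo (cis-fused) array. The facial sense comes from C9: allylic 1,3-strain holds H-9 in the plane of C10=C1, the tether carbon C8 and the oxobutyl chain then lie on opposite faces, and the diene can reach only the face anti to the chain, which makes the chain equatorial (9β), CHO 10β and H-5 α. The step needs chemoselectivity for the enal over the isolated C8=C17 alkene and over intermolecular dimerisation of the dienoate; the first is secured because only the enal is activated, the second by high dilution and low temperature.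

**Step 8**
Reactants: 13 methyl 13,20-dioxo-14,15,18-trinorlabda-3,8(17)-dien-19-oate
Product: 14 methyl 13,13:20,20-bis(ethylenedioxy)-14,15,18-trinorlabda-3,8(17)-dien-19-oate
Conditions: Me3SiOCH2CH2OSiMe3, Me3SiOTf (5 mol %), CH2Cl2, −78 → −20 °C; pyridine
Reagents that add atoms: 1,2-bis(trimethylsilyloxy)ethane, C[Si](C)(C)OCCO[Si](C)(C)C
Why: Aprotic acetalisation with the bis-silyl ether of glycol under Me3SiOTf catalysis masks aldehyde and ketone in one operation at low temperature, where neither the exocyclic alkene nor the enoate should migrate.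

**Step 9**
Reactants: 14 methyl 13,13:20,20-bis(ethylenedioxy)-14,15,18-trinorlabda-3,8(17)-dien-19-oate
Product: 16 methyl 13,13:20,20-bis(ethylenedioxy)-14,15-dinorlabd-8(17)-en-19-oate, via lithium ester enolate 15 (not isolated)
Conditions: LiBH(s-Bu)3, THF, −78 °C; then MeI, DMPU, −78 → 0 °C
Reagents that add atoms: iodomethane, CI
Why: Conjugate hydride addition to the enoate and alkylation of ester enolate 15 (reductive alkylation) set C4, because MeI approaches the exocyclic enolate from the α face (equatorial), away from the axial dioxolanyl group on C10, which places the methyl α and the ester β (axial).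

**Step 10**
Reactants: 16 methyl 13,13:20,20-bis(ethylenedioxy)-14,15-dinorlabd-8(17)-en-19-oate
Product: 17 methyl 13,20-dioxo-14,15-dinorlabd-8(17)-en-19-oate
Conditions: 1 M HCl, THF, rt
Reagents that add atoms: water, O
Why: Acid-catalysed acetal hydrolysis frees both carbonyl groups, and dilute acid at room temperature should leave the exocyclic alkene and the methyl ester alone, while no stereocentre carries a hydrogen α to a liberated carbonyl group.

**Step 11**
Reactants: 17 methyl 13,20-dioxo-14,15-dinorlabd-8(17)-en-19-oate
Product: 19 methyl 20-oxo-13-(trifluoromethylsulfonyloxy)-14,15-dinorlabda-8(17),13(16)-dien-19-oate, via potassium enolate 18 (not isolated)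
Conditions: KN(SiMe3)2 (1.05 equiv), THF, −78 °C; then N-(5-chloropyridin-2-yl)bis(trifluoromethanesulfonimide), −78 °C
Reagents that add atoms: N-(5-chloropyridin-2-yl)bis(trifluoromethanesulfonimide), FC(F)(F)S(=O)(=O)N(c1ccc(Cl)cn1)S(=O)(=O)C(F)(F)F
Why: Kinetic deprotonation of the methyl ketone at its methyl group by the bulky amide and O-sulfonylation give the terminal enol triflate, while the aldehyde has no α-hydrogen and is shielded by the quaternary C10 and the 1,3-diaxial ester.

**Step 12**
Reactants: 19 methyl 20-oxo-13-(trifluoromethylsulfonyloxy)-14,15-dinorlabda-8(17),13(16)-dien-19-oate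
Product: 20 allyl acrylate, the decalin of 17 with the side chain CH2CH2C(=CH2)CO2CH2CH=CH2
Conditions: Pd(OAc)2 (5 mol %), PPh3 (10 mol %), CO (1 atm), allyl alcohol (excess), Et3N, DMF, rt
Reagents that add atoms: carbon monoxide, [C-]#[O+]; allyl alcohol, C=CCO
Why: In this palladium-catalysed alkoxycarbonylation of an alkenyl triflate (oxidative addition to zerovalent palladium, CO insertion, capture of the acylpalladium species by allyl alcohol), CO insertion at room temperature should outrun carbopalladation of the hindered C8=C17 alkene.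

**Step 13**
Reactants: 20 allyl acrylate with the side chain CH2CH2C(=CH2)CO2CH2CH=CH2
Product: 21 methyl 20-oxolabda-8(17),13-dien-16,15-olid-19-oate (CNP0175906.1)
Conditions: second-generation Grubbs catalyst RuCl2(=CHPh)(PCy3)(H2IMes) (5 mol %), CH2Cl2 (0.005 M), reflux
Reagents that add atoms: none
Why: Ring-closing metathesis between the allyl ester and the 1,1-disubstituted acrylate closes the five-membered α-substituted butenolide with loss of ethene, and the hindered exocyclic alkene and the aldehyde should stay inert.

**Compound list**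
1 | (R)-(+)-limonene, (4R)-1-methyl-4-(prop-1-en-2-yl)cyclohex-1-ene | CC1=CC[C@@H](CC1)C(C)=C | starting material
2 | 3-bromo-1-(trimethylsilyl)prop-1-yne | C[Si](C)(C)C#CCBr | starting material
3 | 10-lithiolimonene | CC1=CC[C@@H](CC1)C(=C)C[Li] | intermediate
4 | trimethyl{5-[(1R)-4-methylcyclohex-3-en-1-yl]hex-5-en-1-yn-1-yl}silane | CC1=CC[C@@H](CC1)C(=C)CCC#C[Si](C)(C)C | intermediate
5 | lithium acetylide from 4 | CC1=CC[C@@H](CC1)C(=C)CCC#C[Li] | intermediate
6 | methyl 6-[(1R)-4-methylcyclohex-3-en-1-yl]hept-6-en-2-ynoate | CC1=CC[C@@H](CC1)C(=C)CCC#CC(=O)OC | intermediate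
7 | methyl (2E)-6-[(1R)-4-methylcyclohex-3-en-1-yl]-2-(tributylstannyl)hepta-2,6-dienoate | CC1=CC[C@@H](CC1)C(=C)CC/C=C(\C(=O)OC)[Sn](CCCC)(CCCC)CCCC | intermediate
8 | methyl (2Z)-2-ethenyl-6-[(1R)-4-methylcyclohex-3-en-1-yl]hepta-2,6-dienoate | CC1=CC[C@@H](CC1)C(=C)CC/C=C(\C(=O)OC)C=C | intermediate
9 | ring epoxide of 8 (both epoxide diastereomers) | CC12OC1C[C@@H](CC2)C(=C)CC/C=C(\C(=O)OC)C=C | intermediate
10 | ring 1,2-diol of 8 (diastereomer mixture) | CC1(O)C(O)C[C@@H](CC1)C(=C)CC/C=C(\C(=O)OC)C=C | intermediate
11 | methyl (2Z,7R)-2-ethenyl-6-methylidene-10-oxo-7-(2-oxoethyl)undec-2-enoate | CC(=O)CC[C@H](CC=O)C(=C)CC/C=C(\C(=O)OC)C=C | intermediate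
12 | methyl (2Z,7S)-2-ethenyl-7-(1-formylethenyl)-6-methylidene-10-oxoundec-2-enoate | CC(=O)CC[C@H](C(=C)C=O)C(=C)CC/C=C(\C(=O)OC)C=C | intermediate
13 | methyl 13,20-dioxo-14,15,18-trinorlabda-3,8(17)-dien-19-oate (5α-H, 9α-H, 10β-CHO) | C=C1CC[C@@H]2[C@](C=O)(CCC=C2C(=O)OC)[C@H]1CCC(C)=O | intermediate
14 | methyl 13,13:20,20-bis(ethylenedioxy)-14,15,18-trinorlabda-3,8(17)-dien-19-oate | C=C1CC[C@@H]2[C@](C3OCCO3)(CCC=C2C(=O)OC)[C@H]1CCC1(C)OCCO1 | intermediate
15 | lithium ester enolate (C4=C19) from 14 | C=C1CC[C@@H]2[C@](C3OCCO3)(CCCC2=C(OC)O[Li])[C@H]1CCC1(C)OCCO1 | intermediate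
16 | methyl 13,13:20,20-bis(ethylenedioxy)-14,15-dinorlabd-8(17)-en-19-oate (4α-CH3, 4β-CO2Me) | C=C1CC[C@@H]2[C@](C3OCCO3)(CCC[C@]2(C)C(=O)OC)[C@H]1CCC1(C)OCCO1 | intermediate
17 | methyl 13,20-dioxo-14,15-dinorlabd-8(17)-en-19-oate | C=C1CC[C@@H]2[C@](C=O)(CCC[C@]2(C)C(=O)OC)[C@H]1CCC(C)=O | intermediate
18 | terminal potassium enolate of 17 | C=C1CC[C@@H]2[C@](C=O)(CCC[C@]2(C)C(=O)OC)[C@H]1CCC(=C)O[K] | intermediate
19 | methyl 20-oxo-13-(trifluoromethylsulfonyloxy)-14,15-dinorlabda-8(17),13(16)-dien-19-oate | C=C1CC[C@@H]2[C@](C=O)(CCC[C@]2(C)C(=O)OC)[C@H]1CCC(=C)OS(=O)(=O)C(F)(F)F | intermediate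
20 | allyl acrylate, side chain CH2CH2C(=CH2)CO2CH2CH=CH2 | C=C1CC[C@@H]2[C@](C=O)(CCC[C@]2(C)C(=O)OC)[C@H]1CCC(=C)C(=O)OCC=C | intermediate
21 | methyl 20-oxolabda-8(17),13-dien-16,15-olid-19-oate (CNP0175906.1) | C=C1CC[C@@H]2[C@](C=O)(CCC[C@]2(C)C(=O)OC)[C@H]1CCC1=CCOC1=O | target

**Totals**
Total step count: 13. Longest linear sequence: 13 steps, from 1.

**Steps most likely to fail**

Step 7.
- What may go wrong: the formyl-endo and tether-endo foldings may be told apart too weakly, which would erode the trans ring fusion. The Lewis acid may also trigger a carbonyl-ene closure of the methyl ketone onto the C8=C17 alkene, or transfer a methyl group to the aldehyde.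
- Fallback, from 12: both carbonyl groups are masked first (Me3SiOCH2CH2OSiMe3, catalytic Me3SiOTf, CH2Cl2, −78 °C) to give the bis-dioxolane triene F1.
- Catalytic CF3SO3H at −78 to −40 °C then opens the allylic dioxolane reversibly to a 2-alkenyl oxocarbenium ion. This cationic dienophile undergoes an ionic intramolecular Diels–Alder reaction and recloses to the dioxolane.
- The ketone is thus never exposed to a Lewis acid. The fallback comes back to the route at 14.

Step 11.
- What may go wrong: the amide base or the ketone enolate may add to the free aldehyde, and enolate equilibration may cost regiocontrol.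
- Fallback, from 16, by staged unmasking: pyridinium 4-toluenesulfonate in wet acetone at rt should hydrolyse only the faster ketone ketal, giving the keto acetal F2.
- KN(SiMe3)2 at −78 °C gives its terminal potassium enolate F3, and the same triflimide reagent gives the enol triflate acetal F4.
- Pd(OAc)2/PPh3, CO, allyl alcohol and Et3N give the allyl acrylate acetal F5.
- The second-generation Grubbs catalyst RuCl2(=CHPh)(PCy3)(H2IMes) gives the butenolide acetal F6.
- Hydrolysis with 1 M HCl in THF as the last operation comes back to the route at 21.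

Step 9.
- What may go wrong: hydride delivery to the hindered β-carbon C3 may be slow, 1,2-reduction may compete, the enolate may be quenched by a proton before it is alkylated, or facial selectivity may erode.
- Fallback, from 14: the two events are separated. Mg in MeOH reduces the enoate by electron transfer to the saturated ester F7. Its C4 epimers do not matter, because C4 is made planar again.
- LiN(i-Pr)2 in THF/DMPU at −78 °C then regenerates enolate 15 free of borane, and MeI brings the sequence back to the route at 16.

**Further compounds**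
F1 | step 7 | bis-dioxolane of triene 12 | CC1(OCCO1)CC[C@H](C(=C)C2OCCO2)C(=C)CC/C=C(\C(=O)OC)C=C
F2 | step 11 | methyl 20,20-ethylenedioxy-13-oxo-14,15-dinorlabd-8(17)-en-19-oate | C=C1CC[C@@H]2[C@](C3OCCO3)(CCC[C@]2(C)C(=O)OC)[C@H]1CCC(C)=O
F3 | step 11 | terminal potassium enolate of F2 | C=C1CC[C@@H]2[C@](C3OCCO3)(CCC[C@]2(C)C(=O)OC)[C@H]1CCC(=C)O[K]
F4 | step 11 | enol triflate acetal | C=C1CC[C@@H]2[C@](C3OCCO3)(CCC[C@]2(C)C(=O)OC)[C@H]1CCC(=C)OS(=O)(=O)C(F)(F)F
F5 | step 11 | allyl acrylate acetal | C=C1CC[C@@H]2[C@](C3OCCO3)(CCC[C@]2(C)C(=O)OC)[C@H]1CCC(=C)C(=O)OCC=C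
F6 | step 11 | butenolide acetal (20,20-ethylenedioxy derivative of 21) | C=C1CC[C@@H]2[C@](C3OCCO3)(CCC[C@]2(C)C(=O)OC)[C@H]1CCC1=CCOC1=O
F7 | step 9 | saturated ester, 3,4-dihydro-14 (C4 epimer mixture) | C=C1CC[C@@H]2[C@](C3OCCO3)(CCCC2C(=O)OC)[C@H]1CCC1(C)OCCO1
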